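The over-reaction product is the species I back for the end of these flasks, so I turn the question round and ask what the isomer of the product would need to overtake it.

| flask | substrate | capture agent | remark | time |
|---|---|---|---|---|
| red | 22 mM | 0.56 mM | run made earlier |  |
| amber | 22 mM | 1.1 mM | run made earlier |  |
| dawn | 22 mM | 0.990 mM |  | 20 h |
| summer | 22 mM | 0.440 mM |  | 20 h |
| midnight | 22 mM | 0.660 mM |  | 20 h |

| run | time / h | target / % | open intermediate / % | isomer of the product / % | over-reaction product / % | trapped intermediate / % | substrate / % |
|---|---|---|---|---|---|---|---|
| red | 1.33 | 7.8 | 70.9 | 5.0 | 2.0 | 0.4 | 13.6 |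
| red | 4.00 | 15.6 | 48.8 | 15.6 | 17.1 | 0.9 | 0 |
| red | 6.00 | 13.0 | 33.5 | 21.7 | 29.6 | 0.7 | 0 |
| red | 10.0 | 8.1 | 16.6 | 27.0 | 48.9 | 1.1 | 0 |
| amber | 2.50 | 13.9 | 64.4 | 11.2 | 6.7 | 1.2 | 2.9 |
| amber | 5.00 | 15.1 | 39.8 | 19.3 | 23.9 | 1.8 | 0.2 |
| amber | 8.00 | 10.5 | 23.0 | 25.4 | 40.0 | 2.0 | 0 |
| amber | 10.0 | 7.1 | 16.4 | 26.6 | 47.8 | 1.8 | 0.9 |

(standard deviation of a reading: 0.5 percentage points)

- which of these there is most of at the end, counted by the substrate in it, dawn (open intermediate / trapped intermediate / over-reaction product / isomer of the product / target)
- which of these there is most of at the end, counted by the substrate in it, summer (open intermediate / trapped intermediate / over-reaction product / isomer of the product / target)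
- which of these there is most of at the end, counted by the substrate in it, midnight (open intermediate / trapped intermediate / over-reaction product / isomer of the product / target)
- final amount of the leader among these, as a percentage of the substrate charged, in dawn
- final amount of the leader among these, as a percentage of the substrate charged, in summer
- final amount of the leader among these, as a percentage of the substrate charged, in midnight



The zero of my scale is the even case: the over-reaction product and the isomer of the product level, and the pool of open intermediate plus target dividing equally between them. Any lead raises the price of a tie. I call that price the tie share, the part of the present pool that must reach the isomer of the product for it to draw level once the pool has divided, if it keeps what it holds: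

tie share = 0.5 + (over-reaction product − isomer of the product) / (2 × pool)

red, 10.0 h: pool 24.7%, tie share 94.3%

amber, 10.0 h: tie share 95.1%

Against this I set the selectivity, the isomer's part of what the two products gain between readings. It is 21.5% in red from 6.00 h to 10.0 h, and 23.4% in amber from 5.00 h to 10.0 h, so these readings stand far under the tie.

Amber holds about twice red's [capture agent], yet its tie share sits beside red's. Midnight and dawn lie between those doses, and summer, at 0.440 mM, lies a little under red. I therefore commit to the over-reaction product as leader in dawn, summer and midnight. If red's pool divided at red's selectivity, that product would reach 68.3%, which I take as a rough mark and not as a bound.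

The forecast names the same leader, at 62.8% in dawn, 63.6% in summer and 63.3% in midnight, under my mark, noting “Red and amber otherwise match”.

Dawn ends with the over-reaction product at 64.9%, summer at 65.6% and midnight at 65.3%, each ahead of its isomer of the product.

    substrate → open intermediate (k = 1.50 h⁻¹)
    open intermediate ⇌ target (K = 3.10, k = 0.150 h⁻¹)
    open intermediate ⇌ isomer of the product (K = 2.80, k = 0.0770 h⁻¹)
    open intermediate + capture agent → trapped intermediate (k = 5.80 M⁻¹ h⁻¹)
    target → over-reaction product (k = 0.430 h⁻¹)

In summer at 20 h the pool is 7.21%, so the tie share is 323%, more than the whole pool and higher than red's 94.3%. In the scheme the isomer of the product runs back to open intermediate, and in summer it stands at 26.8% after 10.0 h and 26.3% after 20.0 h. The neighbouring flask is summer read at 5.0 h, with 24.0% over-reaction product, 20.0% isomer of the product, 40.3% open intermediate and 15.0% target. Its tie share is 53.6%, close to the even case. From that reading to 20 h, the isomer of the product takes 13.1% of what the two products gain.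

The runs stem from a simulated flask on assumed constants; the scatter is artificial.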